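**Retrosynthetic overview**
1. Silandrin comes from its 4-O-benzyl ether by hydrogenolysis; the CH2OH group comes from a (4R)-dioxolan-4-yl group by glycol cleavage and aldehyde reduction.
2. The 1,4-benzodioxane ring is disconnected by an inverse-demand hetero-Diels–Alder reaction: the o-quinone of (S)-eriodictyol (heterodiene) plus an E-styrene (dienophile).
3. (S)-Eriodictyol supplies flavanone C-2 and the complete chromanone. E-geometry gives the trans ring, and the dioxolane stereocentre (from D-glyceraldehyde) directs the face and later becomes the CH2OH carbon.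
4. The styrene comes from a Heck reaction of 1-(benzyloxy)-4-bromo-2-methoxybenzene with (S)-4-vinyl-dioxolane, which is made by Wittig methylenation of (R)-glyceraldehyde acetonide.
5. Ring order: all carbocycles and the chromanone are bought; the dioxane ring is the only ring formed (step 3).

Assumption: (S)-eriodictyol, (R)-glyceraldehyde acetonide (from D-mannitol) and 1-(benzyloxy)-4-bromo-2-methoxybenzene are taken as commercial.

**Route**

Step 1
Reactants: 1 (R)-2,2-dimethyl-1,3-dioxolane-4-carbaldehyde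
Product: 2 (S)-2,2-dimethyl-4-vinyl-1,3-dioxolane
Conditions: Ph3PCH3Br, KOtBu, THF, 0 °C; add 1 at −78 °C → rt; distil
Reagents that add atoms: methyltriphenylphosphonium bromide, C[P+](c1ccccc1)(c1ccccc1)c1ccccc1.[Br-]
Why: Wittig methylenation with the non-stabilised ylide; the stereocentre is only carried through (R→S is a CIP priority change, not an inversion) and low-temperature addition limits α-epimerisation.

Step 2
Reactants: 2 (S)-2,2-dimethyl-4-vinyl-1,3-dioxolane; 3 1-(benzyloxy)-4-bromo-2-methoxybenzene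
Product: 4 (4S)-4-{(E)-2-[4-(benzyloxy)-3-methoxyphenyl]ethenyl}-2,2-dimethyl-1,3-dioxolane
Conditions: Pd(OAc)2 (5 mol %), P(o-tol)3 (10 mol %), NaOAc, DMF, 100 °C, sealed tube
Reagents that add atoms: none
Why: Mizoroki–Heck reaction: syn-carbopalladation at the terminal alkene carbon and syn β-hydride elimination toward the benzylic hydrogens give the conjugated E-styrene, leaving the dioxolane stereocentre untouched.

Step 3
Reactants: 4 (4S)-4-{(E)-2-[4-(benzyloxy)-3-methoxyphenyl]ethenyl}-2,2-dimethyl-1,3-dioxolane; 5 (S)-eriodictyol [(2S)-2-(3,4-dihydroxyphenyl)-5,7-dihydroxychroman-4-one]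
Product: 7 (2S)-2-{(2R,3S)-2-[4-(benzyloxy)-3-methoxyphenyl]-3-[(4R)-2,2-dimethyl-1,3-dioxolan-4-yl]-2,3-dihydro-1,4-benzodioxin-6-yl}-5,7-dihydroxychroman-4-one, via 4-[(2S)-5,7-dihydroxy-4-oxochroman-2-yl]cyclohexa-3,5-diene-1,2-dione (eriodictyol o-quinone) 6 (not isolated)
Conditions: Ag2O (2.2 equiv), 4 (2.5 equiv), toluene–acetone 2:1, 4 Å MS, dark, 45 °C; SiO2 chromatography
Reagents that add atoms: none
Why: Ag2O oxidises only the B-ring catechol to o-quinone 6, whose O=C–C=O unit reacts as an electron-poor heterodiene in an inverse-electron-demand hetero-Diels–Alder reaction with the electron-rich styrene 4; suprafacial addition turns E-geometry into the trans-2,3 relationship, addition anti to the allylic dioxolane C–O bond (inside-alkoxy transition state, erythro product) sets 2R,3S, and the bought flavanone C-2 is not touched.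

Step 4
Reactants: 7 the cycloadduct from step 3
Product: 10 (2S)-2-{(2R,3R)-2-[4-(benzyloxy)-3-methoxyphenyl]-3-(hydroxymethyl)-2,3-dihydro-1,4-benzodioxin-6-yl}-5,7-dihydroxychroman-4-one (O-benzylsilandrin), via (2S)-2-{(2R,3R)-2-[4-(benzyloxy)-3-methoxyphenyl]-3-[(1R)-1,2-dihydroxyethyl]-2,3-dihydro-1,4-benzodioxin-6-yl}-5,7-dihydroxychroman-4-one 8 (not isolated), via (2S)-2-{(2R,3S)-2-[4-(benzyloxy)-3-methoxyphenyl]-3-formyl-2,3-dihydro-1,4-benzodioxin-6-yl}-5,7-dihydroxychroman-4-one 9 (not isolated)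
Conditions: H5IO6 (1.3 equiv), EtOAc, 0 °C → rt; filter; then NaBH(OAc)3, THF, 0 °C → rt
Reagents that add atoms: none
Why: Periodic acid hydrolyses the terminal acetonide and cleaves the resulting 1,2-diol (Malaprade glycol cleavage), and NaBH(OAc)3 reduces the aldehyde chemoselectively beside the chelated C-4 ketone, so the former glyceraldehyde stereocentre becomes the CH2OH carbon while the ring stereocentres are retained (3S→3R is a CIP priority change only).

Step 5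
Reactants: 10 O-benzylsilandrin
Product: 11 silandrin, (2S)-5,7-dihydroxy-2-[(2R,3R)-2-(4-hydroxy-3-methoxyphenyl)-3-(hydroxymethyl)-2,3-dihydro-1,4-benzodioxin-6-yl]chroman-4-one
Conditions: H2 (1 atm), 10% Pd/C, EtOAc–MeOH, rt, stop at full conversion
Reagents that add atoms: none
Why: Catalytic hydrogenolysis cleaves the primary benzyl aryl ether much faster than the two hindered secondary benzylic C–O bonds of the benzodioxane and chromanone, freeing the guaiacyl phenol without touching any stereocentre.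

**Compound list**
1 | (R)-2,2-dimethyl-1,3-dioxolane-4-carbaldehyde ((R)-glyceraldehyde acetonide) | O=C[C@H]1COC(C)(C)O1 | starting material
2 | (S)-2,2-dimethyl-4-vinyl-1,3-dioxolane | C=C[C@H]1COC(C)(C)O1 | intermediate
3 | 1-(benzyloxy)-4-bromo-2-methoxybenzene | COc1cc(Br)ccc1OCc1ccccc1 | starting material
4 | (4S)-4-{(E)-2-[4-(benzyloxy)-3-methoxyphenyl]ethenyl}-2,2-dimethyl-1,3-dioxolane | COc1cc(/C=C/[C@H]2COC(C)(C)O2)ccc1OCc1ccccc1 | intermediate
5 | (S)-eriodictyol, (2S)-2-(3,4-dihydroxyphenyl)-5,7-dihydroxychroman-4-one | Oc1ccc([C@@H]2CC(=O)c3c(O)cc(O)cc3O2)cc1O | starting material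
6 | eriodictyol o-quinone, 4-[(2S)-5,7-dihydroxy-4-oxochroman-2-yl]cyclohexa-3,5-diene-1,2-dione (formed in situ) | O=C1C=CC([C@@H]2CC(=O)c3c(O)cc(O)cc3O2)=CC1=O | intermediate
7 | (2S)-2-{(2R,3S)-2-[4-(benzyloxy)-3-methoxyphenyl]-3-[(4R)-2,2-dimethyl-1,3-dioxolan-4-yl]-2,3-dihydro-1,4-benzodioxin-6-yl}-5,7-dihydroxychroman-4-one | COc1cc([C@H]2Oc3ccc([C@@H]4CC(=O)c5c(O)cc(O)cc5O4)cc3O[C@@H]2[C@H]6COC(C)(C)O6)ccc1OCc1ccccc1 | intermediate
8 | (2S)-2-{(2R,3R)-2-[4-(benzyloxy)-3-methoxyphenyl]-3-[(1R)-1,2-dihydroxyethyl]-2,3-dihydro-1,4-benzodioxin-6-yl}-5,7-dihydroxychroman-4-one (formed in situ) | COc1cc([C@H]2Oc3ccc([C@@H]4CC(=O)c5c(O)cc(O)cc5O4)cc3O[C@@H]2[C@H](O)CO)ccc1OCc1ccccc1 | intermediate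
9 | (2S)-2-{(2R,3S)-2-[4-(benzyloxy)-3-methoxyphenyl]-3-formyl-2,3-dihydro-1,4-benzodioxin-6-yl}-5,7-dihydroxychroman-4-one (formed in situ) | COc1cc([C@H]2Oc3ccc([C@@H]4CC(=O)c5c(O)cc(O)cc5O4)cc3O[C@@H]2C=O)ccc1OCc1ccccc1 | intermediate
10 | O-benzylsilandrin, (2S)-2-{(2R,3R)-2-[4-(benzyloxy)-3-methoxyphenyl]-3-(hydroxymethyl)-2,3-dihydro-1,4-benzodioxin-6-yl}-5,7-dihydroxychroman-4-one | COc1cc([C@H]2Oc3ccc([C@@H]4CC(=O)c5c(O)cc(O)cc5O4)cc3O[C@@H]2CO)ccc1OCc1ccccc1 | intermediate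
11 | silandrin, (2S)-5,7-dihydroxy-2-[(2R,3R)-2-(4-hydroxy-3-methoxyphenyl)-3-(hydroxymethyl)-2,3-dihydro-1,4-benzodioxin-6-yl]chroman-4-one | COc1cc([C@H]2Oc3ccc([C@@H]4CC(=O)c5c(O)cc(O)cc5O4)cc3O[C@@H]2CO)ccc1O | target

**Step count**
Total steps: 5. Longest linear sequence: 5 (1 → 2 → 4 → 7 → 10 → 11).

**Three steps most likely to fail**

Step 3 (highest risk). The o-quinone 6 carries no activating group, so the cycloaddition may be slow relative to quinone decay (tautomerisation to the quinone methide, dimerisation). Its two oxygens are electronically almost equal, so the 7-yl regioisomer is expected in a similar amount; it is a constitutional isomer and is removed on silica. Facial selectivity from the dioxolane is expected to be only moderate (about 3–5:1), and the minor isomer is also removed at this stage. Fallback: replace the cycloaddition with a biomimetic one-electron phenol cross-coupling. Setting out from 2, a Heck reaction with commercial 4-bromo-2-methoxyphenol (same catalyst system) gives 4-{(E)-2-[(4S)-2,2-dimethyl-1,3-dioxolan-4-yl]ethenyl}-2-methoxyphenol F1. Ag2CO3 in benzene–acetone at 50 °C with 5 couples a B-ring aryloxyl radical to C-β of the radical from F1, and the neighbouring phenol closes onto the resulting p-quinone methide to give the trans-benzodioxane (2S)-2-{(2R,3S)-3-[(4R)-2,2-dimethyl-1,3-dioxolan-4-yl]-2-(4-hydroxy-3-methoxyphenyl)-2,3-dihydro-1,4-benzodioxin-6-yl}-5,7-dihydroxychroman-4-one F2. Aqueous 80% AcOH at 40 °C removes the acetonide to give (2S)-2-{(2R,3R)-3-[(1R)-1,2-dihydroxyethyl]-2-(4-hydroxy-3-methoxyphenyl)-2,3-dihydro-1,4-benzodioxin-6-yl}-5,7-dihydroxychroman-4-one F3. NaIO4 (1.0 equiv, THF–pH 7 buffer, 0 °C, minutes, relying on glycol cleavage being faster than guaiacol oxidation) gives (2S)-2-[(2R,3S)-3-formyl-2-(4-hydroxy-3-methoxyphenyl)-2,3-dihydro-1,4-benzodioxin-6-yl]-5,7-dihydroxychroman-4-one F4. NaBH(OAc)3 then reduces F4 directly to 11, where the fallback rejoins the route.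

Step 4. Periodic acid may attack the free 5,7-dihydroxy ring, and the α-aryloxy aldehyde 9 can epimerise or undergo β-elimination before reduction. Fallback: a protecting-group detour from 7. Ac2O, pyridine and DMAP give (2S)-2-{(2R,3S)-2-[4-(benzyloxy)-3-methoxyphenyl]-3-[(4R)-2,2-dimethyl-1,3-dioxolan-4-yl]-2,3-dihydro-1,4-benzodioxin-6-yl}-4-oxochroman-5,7-diyl diacetate F5. H5IO6 in EtOAc converts it through (2S)-2-{(2R,3R)-2-[4-(benzyloxy)-3-methoxyphenyl]-3-[(1R)-1,2-dihydroxyethyl]-2,3-dihydro-1,4-benzodioxin-6-yl}-4-oxochroman-5,7-diyl diacetate F6 into (2S)-2-{(2R,3S)-2-[4-(benzyloxy)-3-methoxyphenyl]-3-formyl-2,3-dihydro-1,4-benzodioxin-6-yl}-4-oxochroman-5,7-diyl diacetate F7. NaBH(OAc)3 gives (2S)-2-{(2R,3R)-2-[4-(benzyloxy)-3-methoxyphenyl]-3-(hydroxymethyl)-2,3-dihydro-1,4-benzodioxin-6-yl}-4-oxochroman-5,7-diyl diacetate F8. Acidic methanolysis (AcCl in MeOH, 0 °C → rt) removes the two aryl acetates without base and returns to the route at 10.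

Step 2. The electron-rich aryl bromide is a slow Heck partner and alkene 2 is volatile. β-Hydride elimination toward the dioxolane C–H would destroy the stereocentre, and any Z-alkene would erode the trans purity of step 3. Fallback: build the alkene from the aldehyde instead. Setting out from 1, Takai olefination (CrCl2, CHI3, THF, 0 °C) gives (4S)-4-[(E)-2-iodoethenyl]-2,2-dimethyl-1,3-dioxolane F9. Suzuki–Miyaura coupling with commercial [4-(benzyloxy)-3-methoxyphenyl]boronic acid (Pd(PPh3)4, K2CO3, dioxane–H2O, 60 °C) retains the E-geometry and returns to the route at 4.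

**Further compounds**
F1 | step 3 | 4-{(E)-2-[(4S)-2,2-dimethyl-1,3-dioxolan-4-yl]ethenyl}-2-methoxyphenol | COc1cc(/C=C/[C@H]2COC(C)(C)O2)ccc1O
F2 | step 3 | (2S)-2-{(2R,3S)-3-[(4R)-2,2-dimethyl-1,3-dioxolan-4-yl]-2-(4-hydroxy-3-methoxyphenyl)-2,3-dihydro-1,4-benzodioxin-6-yl}-5,7-dihydroxychroman-4-one | COc1cc([C@H]2Oc3ccc([C@@H]4CC(=O)c5c(O)cc(O)cc5O4)cc3O[C@@H]2[C@H]6COC(C)(C)O6)ccc1O
F3 | step 3 | (2S)-2-{(2R,3R)-3-[(1R)-1,2-dihydroxyethyl]-2-(4-hydroxy-3-methoxyphenyl)-2,3-dihydro-1,4-benzodioxin-6-yl}-5,7-dihydroxychroman-4-one | COc1cc([C@H]2Oc3ccc([C@@H]4CC(=O)c5c(O)cc(O)cc5O4)cc3O[C@@H]2[C@H](O)CO)ccc1O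
F4 | step 3 | (2S)-2-[(2R,3S)-3-formyl-2-(4-hydroxy-3-methoxyphenyl)-2,3-dihydro-1,4-benzodioxin-6-yl]-5,7-dihydroxychroman-4-one | COc1cc([C@H]2Oc3ccc([C@@H]4CC(=O)c5c(O)cc(O)cc5O4)cc3O[C@@H]2C=O)ccc1O
F5 | step 4 | (2S)-2-{(2R,3S)-2-[4-(benzyloxy)-3-methoxyphenyl]-3-[(4R)-2,2-dimethyl-1,3-dioxolan-4-yl]-2,3-dihydro-1,4-benzodioxin-6-yl}-4-oxochroman-5,7-diyl diacetate | COc1cc([C@H]2Oc3ccc([C@@H]4CC(=O)c5c(OC(C)=O)cc(OC(C)=O)cc5O4)cc3O[C@@H]2[C@H]6COC(C)(C)O6)ccc1OCc1ccccc1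
F6 | step 4 | (2S)-2-{(2R,3R)-2-[4-(benzyloxy)-3-methoxyphenyl]-3-[(1R)-1,2-dihydroxyethyl]-2,3-dihydro-1,4-benzodioxin-6-yl}-4-oxochroman-5,7-diyl diacetate | COc1cc([C@H]2Oc3ccc([C@@H]4CC(=O)c5c(OC(C)=O)cc(OC(C)=O)cc5O4)cc3O[C@@H]2[C@H](O)CO)ccc1OCc1ccccc1
F7 | step 4 | (2S)-2-{(2R,3S)-2-[4-(benzyloxy)-3-methoxyphenyl]-3-formyl-2,3-dihydro-1,4-benzodioxin-6-yl}-4-oxochroman-5,7-diyl diacetate | COc1cc([C@H]2Oc3ccc([C@@H]4CC(=O)c5c(OC(C)=O)cc(OC(C)=O)cc5O4)cc3O[C@@H]2C=O)ccc1OCc1ccccc1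
F8 | step 4 | (2S)-2-{(2R,3R)-2-[4-(benzyloxy)-3-methoxyphenyl]-3-(hydroxymethyl)-2,3-dihydro-1,4-benzodioxin-6-yl}-4-oxochroman-5,7-diyl diacetate | COc1cc([C@H]2Oc3ccc([C@@H]4CC(=O)c5c(OC(C)=O)cc(OC(C)=O)cc5O4)cc3O[C@@H]2CO)ccc1OCc1ccccc1
F9 | step 2 | (4S)-4-[(E)-2-iodoethenyl]-2,2-dimethyl-1,3-dioxolane | I/C=C/[C@H]1COC(C)(C)O1
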